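**Retrosynthetic overview**
1. Target ⇐ one-pot hydrogenolysis of eight benzyl ethers and a C8 bromine from the fully protected dimer.
2. Interflavan C4–C6 bond (3,4-cis) ⇐ proposed boron-tethered syn aryl delivery from a catechin C6 boronic acid to the C4 cation of a tri-O-benzyl flavan-3,4-diol of the ent-fisetinidol series.
3. Upper unit ⇐ ring C closed by phenol opening of an enantioenriched chalcone epoxide (Juliá–Colonna), then ketone reduction; rings A and B come from an acetophenone and a benzaldehyde.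
4. Lower unit ⇐ (+)-catechin, bought with its rings and both stereocentres; benzylation, C8 bromination (block), C6 iodination, iodine–magnesium exchange and borylation.
5. Ring order: upper ring C is the only ring built; the halves are then joined and deprotected.

Assumption: the SMILES is read as ent-fisetinidol-(4α→6)-catechin, upper unit 2S,3R,4S (2,3-trans-3,4-cis), lower unit 2R,3S; the acetophenone, the benzaldehyde, (+)-catechin and the catalyst poly-D-leucine are taken as purchasable.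

**Route**

Step 1
Reactants: 1 1-[4-(benzyloxy)-2-hydroxyphenyl]ethan-1-one
Product: 2 1-[4-(benzyloxy)-2-(methoxymethoxy)phenyl]ethan-1-one
Conditions: MOMCl, iPr2NEt, CH2Cl2, 0 → 40 °C
Reagents that add atoms: chloromethyl methyl ether (MOMCl), COCCl
Why: Williamson-type O-alkylation of the chelated phenol; the MOM ether survives the basic steps 2 and 3 and is the acid-labile trigger for ring closure in step 4.

Step 2
Reactants: 2 1-[4-(benzyloxy)-2-(methoxymethoxy)phenyl]ethan-1-one; 3 3,4-bis(benzyloxy)benzaldehyde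
Product: 4 (E)-1-[4-(benzyloxy)-2-(methoxymethoxy)phenyl]-3-[3,4-bis(benzyloxy)phenyl]prop-2-en-1-one
Conditions: KOH, EtOH/THF, rt
Reagents that add atoms: none
Why: Claisen–Schmidt aldol condensation of a methyl ketone with a non-enolisable aldehyde; E1cB dehydration gives the conjugated (E)-enone.

Step 3
Reactants: 4 (E)-chalcone
Product: 5 [4-(benzyloxy)-2-(methoxymethoxy)phenyl][(2S,3R)-3-[3,4-bis(benzyloxy)phenyl]oxiran-2-yl]methanone
Conditions: poly-D-leucine, 30% aq. H2O2, NaOH, Bu4NBr (cat.), toluene, rt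
Reagents that add atoms: hydrogen peroxide, OO
Why: Juliá–Colonna epoxidation; the hydroperoxide anion adds to the enone held by hydrogen bonds at the N-terminus of the helical poly-D-leucine, which exposes one face and gives the (2S,3R) epoxide (the L-polymer gives 2R,3S), fixing the future C3 and the trans relationship.

Step 4
Reactants: 5 MOM-protected (2S,3R) chalcone epoxide
Product: 7 (2S,3S)-7-(benzyloxy)-2-[3,4-bis(benzyloxy)phenyl]-3-hydroxychroman-4-one, via free-phenol epoxide 6 (not isolated)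
Conditions: conc. HCl, MeOH/THF, 55 °C; recrystallisation
Reagents that add atoms: none
Why: Acidic methanolysis of the MOM acetal frees phenol 6, which opens the protonated epoxide at the benzylic carbon (6-endo cyclisation); C3 keeps the configuration from step 3 and C2 forms trans (inversion at the benzylic carbon, also the thermodynamic isomer), and recrystallisation raises the ee.

Step 5
Reactants: 7 (2S,3S)-tri-O-benzyl dihydroflavonol
Product: 8 (2S,3R,4S)-7-(benzyloxy)-2-[3,4-bis(benzyloxy)phenyl]chromane-3,4-diol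
Conditions: NaBH4, MeOH/THF, 0 °C
Reagents that add atoms: none
Why: Ketone reduction; axial hydride attack on the half-chair places the new 4-OH equatorial and trans to 3-OH (4S), and this centre is erased again in step 11, so any 3,4-cis diol can be carried along.

Step 6
Reactants: 9 (+)-catechin, (2R,3S)-2-(3,4-dihydroxyphenyl)chromane-3,5,7-triol
Product: 10 (2R,3S)-5,7-bis(benzyloxy)-2-[3,4-bis(benzyloxy)phenyl]chroman-3-ol
Conditions: BnBr (4.4 equiv), K2CO3, DMF, 0 °C → rt
Reagents that add atoms: benzyl bromide, BrCc1ccccc1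
Why: Williamson etherification; K2CO3 deprotonates only the four phenols, so the secondary alcohol and both stereocentres are untouched.

Step 7
Reactants: 10 tetra-O-benzylcatechin
Product: 11 (2R,3S)-5,7-bis(benzyloxy)-2-[3,4-bis(benzyloxy)phenyl]-8-bromochroman-3-ol
Conditions: NBS (1.0 equiv), CH2Cl2, −78 °C → rt
Reagents that add atoms: N-bromosuccinimide, O=C1CCC(=O)N1Br
Why: Electrophilic aromatic bromination; C8 is the most reactive position of the 5,7-dibenzyloxy ring, so one equivalent at low temperature gives the 8-bromide that later blocks C8.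

Step 8
Reactants: 11 8-bromo-tetra-O-benzylcatechin
Product: 12 (2R,3S)-3,5,7-tris(benzyloxy)-2-[3,4-bis(benzyloxy)phenyl]-8-bromochromane
Conditions: NaH, BnBr, Bu4NI (cat.), THF/DMF, 0 °C → rt
Reagents that add atoms: benzyl bromide, BrCc1ccccc1
Why: Williamson etherification of the C3 alkoxide; it caps the last hydroxyl so that it cannot quench the Grignard reagent in step 10 or bind boron in step 11.

Step 9
Reactants: 12 8-bromo-penta-O-benzylcatechin
Product: 13 (2R,3S)-3,5,7-tris(benzyloxy)-2-[3,4-bis(benzyloxy)phenyl]-8-bromo-6-iodochromane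
Conditions: NIS (1.1 equiv), TFA (cat.), CH2Cl2/MeCN, 0 °C → rt
Reagents that add atoms: N-iodosuccinimide, O=C1CCC(=O)N1I
Why: Electrophilic aromatic iodination at C6, the only free position of the lower ring A and flanked by two benzyloxy groups; ring B is far less activated.

Step 10
Reactants: 13 8-bromo-6-iodo-penta-O-benzylcatechin
Product: 16 [(2R,3S)-3,5,7-tris(benzyloxy)-2-[3,4-bis(benzyloxy)phenyl]-8-bromochroman-6-yl]boronic acid, via arylmagnesium chloride 14 (not isolated), via chloromagnesium aryltrimethoxyborate 15 (not isolated)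
Conditions: iPrMgCl·LiCl (1.1 equiv), THF, −30 °C; B(OMe)3, −30 °C → rt; 1 M HCl to pH 6; used without chromatography
Reagents that add atoms: trimethyl borate, COB(OC)OC; water, O
Why: Iodine–magnesium exchange is much faster at the carbon–iodine than at the carbon–bromine bond; the aryl Grignard reagent is trapped by trimethyl borate and mild hydrolysis gives the boronic acid.

Step 11
Reactants: 8 (2S,3R,4S)-tri-O-benzyl flavan-3,4-diol; 16 catechin C6 boronic acid
Product: 19 (2S,3R,4S)-7-(benzyloxy)-2-[3,4-bis(benzyloxy)phenyl]-4-[(2R,3S)-3,5,7-tris(benzyloxy)-2-[3,4-bis(benzyloxy)phenyl]-8-bromochroman-6-yl]chroman-3-ol, via cyclic boronate 17 (not isolated), via C3 borate ester 18 (not isolated)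
Conditions: 4 Å MS, CH2Cl2, rt, 2 h; then TMSOTf (10 mol %), 0.01 M, −78 → −30 °C; aq. NaHCO3
Reagents that add atoms: none
Why: Proposed new method: diol 8 and boronic acid 16 condense to the strained trans-fused dioxaborolane 17, the silyl triflate ionises its benzylic, para-benzyloxy-stabilised C4–O bond while boron stays on O3, and the very electron-rich aryl group on boron attacks the C4 cation at its ipso carbon through a five-membered C4···C(ipso)–B–O3–C3 transition state that can only reach the face syn to O3, so the new bond is 3,4-cis (4S) and at C6, with boron leaving as the C3 borate 18 that is hydrolysed on work-up; the closest known reaction types are hydroxyl-directed Petasis-type boronate additions to cyclic N-acyliminium ions and boron-mediated aglycon delivery to 1,2-anhydro sugars.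

Step 12
Reactants: 19 protected 3,4-cis dimer
Product: 20 (2S,3R,4S)-2-(3,4-dihydroxyphenyl)-4-[(2R,3S)-2-(3,4-dihydroxyphenyl)-3,5,7-trihydroxychroman-6-yl]chromane-3,7-diol
Conditions: H2 (1 atm), Pd(OH)2/C, Et3N, THF/MeOH/H2O, rt
Reagents that add atoms: none
Why: Hydrogenolysis of the eight benzyl ethers and hydrodebromination at C8 with Et3N as HBr scavenger; no stereocentre is touched under these mild conditions.

**Compound list**
1 | 1-[4-(benzyloxy)-2-hydroxyphenyl]ethan-1-one | CC(=O)c1ccc(OCc2ccccc2)cc1O | starting material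
2 | 1-[4-(benzyloxy)-2-(methoxymethoxy)phenyl]ethan-1-one | CC(=O)c1ccc(OCc2ccccc2)cc1OCOC | intermediate
3 | 3,4-bis(benzyloxy)benzaldehyde | O=Cc1ccc(OCc2ccccc2)c(OCc2ccccc2)c1 | starting material
4 | (E)-1-[4-(benzyloxy)-2-(methoxymethoxy)phenyl]-3-[3,4-bis(benzyloxy)phenyl]prop-2-en-1-one | COCOc1cc(OCc2ccccc2)ccc1C(=O)/C=C/c1ccc(OCc2ccccc2)c(OCc2ccccc2)c1 | intermediate
5 | [4-(benzyloxy)-2-(methoxymethoxy)phenyl][(2S,3R)-3-[3,4-bis(benzyloxy)phenyl]oxiran-2-yl]methanone | COCOc1cc(OCc2ccccc2)ccc1C(=O)[C@H]1O[C@@H]1c1ccc(OCc2ccccc2)c(OCc2ccccc2)c1 | intermediate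
6 | [4-(benzyloxy)-2-hydroxyphenyl][(2S,3R)-3-[3,4-bis(benzyloxy)phenyl]oxiran-2-yl]methanone | Oc1cc(OCc2ccccc2)ccc1C(=O)[C@H]1O[C@@H]1c1ccc(OCc2ccccc2)c(OCc2ccccc2)c1 | intermediate
7 | (2S,3S)-7-(benzyloxy)-2-[3,4-bis(benzyloxy)phenyl]-3-hydroxychroman-4-one | O=C1[C@@H](O)[C@H](c2ccc(OCc3ccccc3)c(OCc3ccccc3)c2)Oc2cc(OCc3ccccc3)ccc12 | intermediate
8 | (2S,3R,4S)-7-(benzyloxy)-2-[3,4-bis(benzyloxy)phenyl]chromane-3,4-diol (2,3-trans-3,4-trans) | O[C@@H]1[C@@H](O)[C@H](c2ccc(OCc3ccccc3)c(OCc3ccccc3)c2)Oc2cc(OCc3ccccc3)ccc12 | intermediate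
9 | (+)-catechin, (2R,3S)-2-(3,4-dihydroxyphenyl)chromane-3,5,7-triol | O[C@H]1Cc2c(O)cc(O)cc2O[C@@H]1c1ccc(O)c(O)c1 | starting material
10 | (2R,3S)-5,7-bis(benzyloxy)-2-[3,4-bis(benzyloxy)phenyl]chroman-3-ol | O[C@H]1Cc2c(OCc3ccccc3)cc(OCc3ccccc3)cc2O[C@@H]1c1ccc(OCc2ccccc2)c(OCc2ccccc2)c1 | intermediate
11 | (2R,3S)-5,7-bis(benzyloxy)-2-[3,4-bis(benzyloxy)phenyl]-8-bromochroman-3-ol | O[C@H]1Cc2c(OCc3ccccc3)cc(OCc3ccccc3)c(Br)c2O[C@@H]1c1ccc(OCc2ccccc2)c(OCc2ccccc2)c1 | intermediate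
12 | (2R,3S)-3,5,7-tris(benzyloxy)-2-[3,4-bis(benzyloxy)phenyl]-8-bromochromane | c1ccccc1CO[C@H]1Cc2c(OCc3ccccc3)cc(OCc3ccccc3)c(Br)c2O[C@@H]1c1ccc(OCc2ccccc2)c(OCc2ccccc2)c1 | intermediate
13 | (2R,3S)-3,5,7-tris(benzyloxy)-2-[3,4-bis(benzyloxy)phenyl]-8-bromo-6-iodochromane | c1ccccc1CO[C@H]1Cc2c(OCc3ccccc3)c(I)c(OCc3ccccc3)c(Br)c2O[C@@H]1c1ccc(OCc2ccccc2)c(OCc2ccccc2)c1 | intermediate
14 | C6 arylmagnesium chloride derived from 13 (magnesium in place of iodine) | c1ccccc1CO[C@H]1Cc2c(OCc3ccccc3)c([Mg]Cl)c(OCc3ccccc3)c(Br)c2O[C@@H]1c1ccc(OCc2ccccc2)c(OCc2ccccc2)c1 | intermediate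
15 | chloromagnesium salt of the C6 aryl(trimethoxy)borate | c1ccccc1CO[C@H]1Cc2c(OCc3ccccc3)c([B-](OC)(OC)OC)c(OCc3ccccc3)c(Br)c2O[C@@H]1c1ccc(OCc2ccccc2)c(OCc2ccccc2)c1.[Mg+]Cl | intermediate
16 | [(2R,3S)-3,5,7-tris(benzyloxy)-2-[3,4-bis(benzyloxy)phenyl]-8-bromochroman-6-yl]boronic acid | c1ccccc1CO[C@H]1Cc2c(OCc3ccccc3)c(B(O)O)c(OCc3ccccc3)c(Br)c2O[C@@H]1c1ccc(OCc2ccccc2)c(OCc2ccccc2)c1 | intermediate
17 | cyclic boronate: 1,3,2-dioxaborolane in which boron bridges O3 and O4 of diol 8 (trans-fused) and carries C6 of the lower unit | B3(c4c(OCc5ccccc5)c5C[C@H](OCc6ccccc6)[C@@H](c6ccc(OCc7ccccc7)c(OCc7ccccc7)c6)Oc5c(Br)c4OCc4ccccc4)O[C@@H]1[C@@H](O3)[C@H](c3ccc(OCc4ccccc4)c(OCc4ccccc4)c3)Oc2cc(OCc3ccccc3)ccc12 | intermediate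
18 | C3 dihydroxyboryl (borate) ester of 19 | c1ccccc1COc1ccc2c(c1)O[C@@H](c1ccc(OCc3ccccc3)c(OCc3ccccc3)c1)[C@H](OB(O)O)[C@@H]2c1c(OCc3ccccc3)c(Br)c2c(c1OCc1ccccc1)C[C@H](OCc1ccccc1)[C@@H](c1ccc(OCc3ccccc3)c(OCc3ccccc3)c1)O2 | intermediate
19 | (2S,3R,4S)-7-(benzyloxy)-2-[3,4-bis(benzyloxy)phenyl]-4-[(2R,3S)-3,5,7-tris(benzyloxy)-2-[3,4-bis(benzyloxy)phenyl]-8-bromochroman-6-yl]chroman-3-ol (2,3-trans-3,4-cis) | c1ccccc1COc1ccc2c(c1)O[C@@H](c1ccc(OCc3ccccc3)c(OCc3ccccc3)c1)[C@H](O)[C@@H]2c1c(OCc3ccccc3)c(Br)c2c(c1OCc1ccccc1)C[C@H](OCc1ccccc1)[C@@H](c1ccc(OCc3ccccc3)c(OCc3ccccc3)c1)O2 | intermediate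
20 | (2S,3R,4S)-2-(3,4-dihydroxyphenyl)-4-[(2R,3S)-2-(3,4-dihydroxyphenyl)-3,5,7-trihydroxychroman-6-yl]chromane-3,7-diol | Oc1ccc2c(c1)O[C@@H](c1ccc(O)c(O)c1)[C@H](O)[C@@H]2c1c(O)cc2c(c1O)C[C@H](O)[C@@H](c1ccc(O)c(O)c1)O2 | target

**Summary**
Total steps: 12. Longest linear sequence: 7 (steps 1, 2, 3, 4, 5, 11, 12; the catechin branch 6–10, 11, 12 is equally long).

**Steps most likely to fail**

Step 11 (the proposed boron-tethered coupling). It is unproven, and protodeboronation of 16 or untethered attack would erode the cis selectivity. The fallback uses known chemistry and sets out from diol 8 and the C6–H bromide 12 (3 equiv). The established Lewis-acid flavanyl Friedel–Crafts coupling (TMSOTf, CH2Cl2, −78 °C) is run without any tether. The C8 bromine still forces attack at C6, but the C4 cation is now attacked from both faces, giving 19 together with its 3,4-trans C4 epimer F1. The two are separated by preparative HPLC and the route is rejoined at 19.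

Step 10 (boronic acid formation). The doubly ortho-oxygenated boronic acid may protodeboronate during exchange or work-up. The fallback sets out from iodide 13. A zerovalent-palladium-catalysed borylation selective for the carbon–iodine bond (Pd(OAc)2, SPhos, pinacolborane, Et3N, dioxane, 60 °C) gives the bench-stable pinacol boronate F2. This is cleaved just before use (NaIO4, NH4OAc, acetone/H2O) and the route is rejoined at 16.

Step 4 (acid cyclisation). The benzylic cation can lead to aryl migration, and acid-induced epimerisation of any 2,3-cis isomer can lower the ee.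

**Further compounds**
F1 | step 11 | (2S,3R,4R)-7-(benzyloxy)-2-[3,4-bis(benzyloxy)phenyl]-4-[(2R,3S)-3,5,7-tris(benzyloxy)-2-[3,4-bis(benzyloxy)phenyl]-8-bromochroman-6-yl]chroman-3-ol (3,4-trans C4 epimer of 19) | c1ccccc1COc1ccc2c(c1)O[C@@H](c1ccc(OCc3ccccc3)c(OCc3ccccc3)c1)[C@H](O)[C@H]2c1c(OCc3ccccc3)c(Br)c2c(c1OCc1ccccc1)C[C@H](OCc1ccccc1)[C@@H](c1ccc(OCc3ccccc3)c(OCc3ccccc3)c1)O2
F2 | step 10 | 2-[(2R,3S)-3,5,7-tris(benzyloxy)-2-[3,4-bis(benzyloxy)phenyl]-8-bromochroman-6-yl]-4,4,5,5-tetramethyl-1,3,2-dioxaborolane | c1ccccc1CO[C@H]1Cc2c(OCc3ccccc3)c(B3OC(C)(C)C(C)(C)O3)c(OCc3ccccc3)c(Br)c2O[C@@H]1c1ccc(OCc2ccccc2)c(OCc2ccccc2)c1
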